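**Plan**
1. Retrosynthetic cuts, in order: oxane O1–C2 together with C3–Br (bromoetherification); the chain at oxane C6 back to a cyclohexyl methyl ketone (allylboration, B-alkyl coupling); cyclohexane C5–C6 together with C4–Br in one cut, to an acyclic α-methylene ketone; then C3–Cl (from C–OH) and C2–C3 (carbonyl allylation).
2. Enabling feature: cyclohexane C1 is bonded to oxane C6, a fully substituted O-bearing carbon that can be carried as C=O. Ring C6 is then the β-carbon of an α-methylene ketone (polarity reversed), and ring C5 is the CH2 end of an isopropenyl group whose inner carbon is the future C4 (CBr) and whose allylic carbon is C3–Cl.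
3. Forward: chain assembly (steps 1–4), cyclohexane by bromide-terminated cyclisation (step 5), carbinol and side chain (steps 6–8), oxane last (step 9).
4. Stereochemistry: cyclohexane C3 by chromium catalysis, then SN2 inversion; C4 and C1 relayed from C3 in step 5; oxane C6 by reagent control (the ring cannot bias it, because C1 carries two CH2 arms); oxane C3 relayed from oxane C6 in the chair bromoetherification.

Key step: step 5

Assumption: the ligand enantiomer in step 1 and the allylborane enantiomer in step 6 are chosen to give the configurations drawn (sense of induction to be confirmed on a model aldehyde and a model methyl ketone); the allylborane is not commercial and is made beforehand by the known ring expansion of B-methoxy-9-borabicyclo[3.3.1]nonane and resolution.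

Step 1
Reactants: 1 2-methylprop-2-enal; 2 ethyl 2-(bromomethyl)prop-2-enoate
Product: 4 ethyl (4S)-4-hydroxy-5-methyl-2-methylidenehex-5-enoate, via silyl ether 3 (not isolated)
Conditions: CrCl2 (10 mol%), chiral 1,8-bis(oxazolinyl)carbazole ligand (12 mol%), Mn, TMSCl, THF, rt; then citric acid, MeOH, 0 °C
Reagents that add atoms: none
Why: Catalytic asymmetric Nozaki–Hiyama–Kishi (Barbier-type) allylation, in which the ligand-bound chromium 2-(ethoxycarbonyl)allyl species adds to the aldehyde through a closed six-membered transition state and sets C4 (S) by catalyst control, while mild acidic cleavage of silyl ether 3 should keep the γ-hydroxy ester from lactonising.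

Step 2
Reactants: 4 ethyl (4S)-4-hydroxy-5-methyl-2-methylidenehex-5-enoate
Product: 5 ethyl (4R)-4-chloro-5-methyl-2-methylidenehex-5-enoate
Conditions: PPh3, Cl3CCOCCl3, CH2Cl2, 0 °C
Reagents that add atoms: hexachloroacetone, ClC(Cl)(Cl)C(=O)C(Cl)(Cl)Cl
Why: Appel-type chlorination of a secondary allylic alcohol by SN2 displacement of the oxyphosphonium group should turn 4S-OH into 4R-Cl with inversion and without allylic transposition, and it is done at the ester stage because an ester carbonyl is a poor neighbouring group.

Step 3
Reactants: 5 ethyl (4R)-4-chloro-5-methyl-2-methylidenehex-5-enoate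
Product: 6 (4R)-4-chloro-N-methoxy-N,5-dimethyl-2-methylidenehex-5-enamide
Conditions: MeNH(OMe)·HCl, i-PrMgCl, THF, −20 °C
Reagents that add atoms: N,O-dimethylhydroxylamine hydrochloride, CNOC.Cl
Why: Aminolysis of the ester by the chloromagnesium amide gives the N-methoxy-N-methylamide at a temperature where neither the allylic chloride nor the acrylate β-carbon should be attacked.

Step 4
Reactants: 6 (4R)-4-chloro-N-methoxy-N,5-dimethyl-2-methylidenehex-5-enamide
Product: 8 (5R)-5-chloro-6-methyl-3-methylidenehept-6-en-2-one, via magnesium chelate 7 (not isolated)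
Conditions: MeMgBr, THF, −78 → −20 °C; then 1 M HCl, 0 °C
Reagents that add atoms: methylmagnesium bromide, C[Mg]Br
Why: Grignard addition to the N-methoxy-N-methylamide stops at the five-membered chelate 7, which releases the methyl ketone only on acidic quench (the acid also keeps the freed amine from adding to the enone); 8 is used at once.

Step 5
Reactants: 8 (5R)-5-chloro-6-methyl-3-methylidenehept-6-en-2-one
Product: 10 1-[(1S,3R,4R)-4-bromo-3-chloro-4-methylcyclohexyl]ethan-1-one, via titanium enolate 9 (not isolated)
Conditions: TiBr4 (1.2 equiv), CH2Cl2, −78 → −40 °C; aq. NaHCO3; then p-TsOH (cat.), CH2Cl2, rt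
Reagents that add atoms: titanium tetrabromide, Br[Ti](Br)(Br)Br
Why: TiBr4 binds the ketone oxygen so that the exocyclic CH2 of the α-methylene ketone (future ring C6) becomes electrophilic, and the CH2 end of the isopropenyl group (future C5) attacks it through a chair transition state to give titanium enolate and a tertiary cation at future C4; the closest known reaction type is the Lewis-acid-promoted conjugate (Michael-type) addition of an alkene to an enone run as a cation–olefin cyclisation with halide termination. The six-membered ring closes 6-endo-trig with respect to the isopropenyl alkene, the enone being attacked at its exocyclic β-carbon. The cation is bridged by the neighbouring axial chlorine on C3 (chloronium ion), and bromide from the titanate opens it at the tertiary carbon from the opposite face, so C4 (R) is set trans-diaxial to C3–Cl by neighbouring-group control from the one existing stereocentre. C1 (S) is set when enolate 9 is protonated and the ketone is equilibrated under acid, the acetyl group taking the equatorial position trans to the axial chlorine. The step needs conjugate rather than carbonyl attack (both would close a six-membered ring) and bromide capture rather than proton loss or ionisation of the allylic C–Cl; the hindered methyl ketone, the low temperature, a single equivalent of a Lewis acid that carries its own bromide, and the thermodynamic preference for the tertiary bromide should secure this.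

Step 6
Reactants: 10 1-[(1S,3R,4R)-4-bromo-3-chloro-4-methylcyclohexyl]ethan-1-one
Product: 12 (2S)-2-[(1S,3R,4R)-4-bromo-3-chloro-4-methylcyclohexyl]pent-4-en-2-ol, via borinate 11 (not isolated)
Conditions: B-allyl-10-phenyl-9-borabicyclo[3.3.2]decane (one enantiomer, 1.3 equiv), Et2O, −78 °C; then MeOH, aq. NH4Cl
Reagents that add atoms: B-allyl-10-phenyl-9-borabicyclo[3.3.2]decane, C=CCB1C2CCCC(CCC2)C1c1ccccc1
Why: Asymmetric allylboration of a methyl ketone through a closed six-membered transition state in which the chiral borabicyclodecane distinguishes methyl from the branched cyclohexyl group, so allyl should add to the Si face and set the carbinol carbon (future oxane C6) as S by reagent control, independent of the remote ring stereocentres.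

Step 7
Reactants: 12 (2S)-2-[(1S,3R,4R)-4-bromo-3-chloro-4-methylcyclohexyl]pent-4-en-2-ol
Product: 14 (2S)-2-[(1S,3R,4R)-4-bromo-3-chloro-4-methylcyclohexyl]-6-methylhept-6-en-2-ol, via alkylborane 13 (not isolated)
Conditions: 9-BBN dimer, THF, rt; then 2-bromopropene, PdCl2(dppf) (5 mol%), K3PO4 (aq.), DMF, rt
Reagents that add atoms: 2-bromopropene, CC(Br)=C
Why: Anti-Markovnikov hydroboration of the terminal alkene followed by B-alkyl Suzuki–Miyaura coupling builds the full carbon chain under mild, weakly basic conditions that the β-chloro tertiary bromide should tolerate.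

Step 8
Reactants: 14 (2S)-2-[(1S,3R,4R)-4-bromo-3-chloro-4-methylcyclohexyl]-6-methylhept-6-en-2-ol
Product: 15 (2S)-2-[(1S,3R,4R)-4-bromo-3-chloro-4-methylcyclohexyl]-6-methylhept-5-en-2-ol
Conditions: chloro[N,N′-bis(3,5-di-tert-butylsalicylidene)cyclohexane-1,2-diaminato]cobalt (3 mol%), PhSiH3 (6 mol%), benzene, rt
Reagents that add atoms: none
Why: Cobalt hydride hydrogen-atom-transfer isomerisation (reversible H-atom addition to the CH2 terminus, abstraction from the neighbouring CH2) moves the 1,1-disubstituted alkene by one position into the more stable trisubstituted alkene without creating a stereocentre.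

Step 9
Reactants: 15 (2S)-2-[(1S,3R,4R)-4-bromo-3-chloro-4-methylcyclohexyl]-6-methylhept-5-en-2-ol
Product: 16 (3R,6S)-3-bromo-6-[(1S,3R,4R)-4-bromo-3-chloro-4-methylcyclohexyl]-2,2,6-trimethyloxane
Conditions: 2,4,4,6-tetrabromocyclohexa-2,5-dien-1-one (1.1 equiv), MeNO2, 0 °C → rt
Reagents that add atoms: 2,4,4,6-tetrabromocyclohexa-2,5-dien-1-one, O=C1C(Br)=CC(Br)(Br)C=C1Br
Why: Bromoetherification in which the bromonium ion of the trisubstituted alkene is opened at its tertiary carbon by the tertiary hydroxyl (6-endo, Markovnikov) through a chair transition state with bromine equatorial and the larger cyclohexyl group equatorial (methyl axial) at the carbinol carbon, which should set oxane C3 (R) from oxane C6.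

**Compound list**
1 | 2-methylprop-2-enal | CC(=C)C=O | starting material
2 | ethyl 2-(bromomethyl)prop-2-enoate | CCOC(=O)C(=C)CBr | starting material
3 | ethyl (4S)-5-methyl-2-methylidene-4-(trimethylsilyloxy)hex-5-enoate | CCOC(=O)C(=C)C[C@H](O[Si](C)(C)C)C(C)=C | intermediate (not isolated)
4 | ethyl (4S)-4-hydroxy-5-methyl-2-methylidenehex-5-enoate | CCOC(=O)C(=C)C[C@H](O)C(C)=C | intermediate
5 | ethyl (4R)-4-chloro-5-methyl-2-methylidenehex-5-enoate | CCOC(=O)C(=C)C[C@@H](Cl)C(C)=C | intermediate
6 | (4R)-4-chloro-N-methoxy-N,5-dimethyl-2-methylidenehex-5-enamide | CON(C)C(=O)C(=C)C[C@@H](Cl)C(C)=C | intermediate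
7 | bromomagnesium alkoxide (N,O-chelate) of the methyl adduct of 6, hemiaminal carbon not defined | CON(C)C(C)(O[Mg]Br)C(=C)C[C@@H](Cl)C(C)=C | intermediate (not isolated)
8 | (5R)-5-chloro-6-methyl-3-methylidenehept-6-en-2-one | CC(=O)C(=C)C[C@@H](Cl)C(C)=C | intermediate
9 | tribromotitanium enolate, {1-[(3R,4R)-4-bromo-3-chloro-4-methylcyclohexylidene]ethoxy}tribromotitanium, enolate geometry not defined | CC(O[Ti](Br)(Br)Br)=C1CC[C@@](C)(Br)[C@H](Cl)C1 | intermediate (not isolated)
10 | 1-[(1S,3R,4R)-4-bromo-3-chloro-4-methylcyclohexyl]ethan-1-one | CC(=O)[C@H]1CC[C@@](C)(Br)[C@H](Cl)C1 | intermediate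
11 | 10-phenyl-9-borabicyclo[3.3.2]decan-9-yl borinate of 12 (auxiliary centres as in the reagent) | C=CC[C@](C)(OB1C2CCCC(CCC2)C1c1ccccc1)[C@H]1CC[C@@](C)(Br)[C@H](Cl)C1 | intermediate (not isolated)
12 | (2S)-2-[(1S,3R,4R)-4-bromo-3-chloro-4-methylcyclohexyl]pent-4-en-2-ol | C[C@](O)(CC=C)[C@H]1CC[C@@](C)(Br)[C@H](Cl)C1 | intermediate
13 | (2S)-5-(9-borabicyclo[3.3.1]nonan-9-yl)-2-[(1S,3R,4R)-4-bromo-3-chloro-4-methylcyclohexyl]pentan-2-ol | C[C@](O)(CCCB1C2CCCC1CCC2)[C@H]1CC[C@@](C)(Br)[C@H](Cl)C1 | intermediate (not isolated)
14 | (2S)-2-[(1S,3R,4R)-4-bromo-3-chloro-4-methylcyclohexyl]-6-methylhept-6-en-2-ol | C[C@](O)(CCCC(C)=C)[C@H]1CC[C@@](C)(Br)[C@H](Cl)C1 | intermediate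
15 | (2S)-2-[(1S,3R,4R)-4-bromo-3-chloro-4-methylcyclohexyl]-6-methylhept-5-en-2-ol | C[C@](O)(CCC=C(C)C)[C@H]1CC[C@@](C)(Br)[C@H](Cl)C1 | intermediate
16 | (3R,6S)-3-bromo-6-[(1S,3R,4R)-4-bromo-3-chloro-4-methylcyclohexyl]-2,2,6-trimethyloxane | CC1(C)O[C@](C)([C@H]2CC[C@@](C)(Br)[C@H](Cl)C2)CC[C@H]1Br | target

**Totals**
Total step count: 9. Longest linear sequence: 9 steps.

**Steps most likely to fail**

Step 5. What may go wrong: ionisation or halide exchange at the allylic C–Cl under the bromide Lewis acid, attack at the carbonyl carbon in place of conjugate attack, or loss of a proton from the tertiary cation in place of bromide capture. The fallback sets out from 8 and separates ring closure from bromide delivery. Me2AlCl (CH2Cl2, −78 °C) should promote the conjugate ene cyclisation without halide capture and give 1-[(1S,3R)-3-chloro-4-methylidenecyclohexyl]ethan-1-one F1 (any endocyclic alkene isomer converges in the next operation). Markovnikov hydrobromination (HBr, CH2Cl2, −78 °C) should then place bromide on the tertiary carbon anti to the neighbouring chlorine, and the route is rejoined at 10.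

Step 9. What may go wrong: competing five-membered (oxolane) ring closure at the secondary carbon of the bromonium ion, and poor face selectivity in bromonium formation. The fallback sets out from 15 and goes through oxymercuration. Hg(OCOCF3)2 (MeNO2, 0 °C), then aqueous KBr, should give the reversible, Markovnikov 6-endo cyclisation product bromo{(3R,6S)-6-[(1S,3R,4R)-4-bromo-3-chloro-4-methylcyclohexyl]-2,2,6-trimethyloxan-3-yl}mercury F4. Brominative demercuration (Br2, LiBr, pyridine, O2) through the oxan-3-yl radical should then give the equatorial bromide, and the route is rejoined at 16.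

Step 8. What may go wrong: isomerisation past the trisubstituted position, radical reduction of the tertiary C–Br by the cobalt hydride system, or bromine-free hydroalkoxylation. The fallback sets out from 12 and replaces steps 7 and 8 by a carbonyl olefination. Hydroboration–oxidation (9-BBN, THF; NaBO3, H2O) should give (4S)-4-[(1S,3R,4R)-4-bromo-3-chloro-4-methylcyclohexyl]pentane-1,4-diol F2. Oxidation of the primary alcohol (SO3·pyridine, DMSO, Et3N) should give the lactol (5S)-5-[(1S,3R,4R)-4-bromo-3-chloro-4-methylcyclohexyl]-5-methyloxolan-2-ol F3. Wittig olefination with Ph3P=C(CH3)2 (THF, 0 °C) then installs the trisubstituted alkene, and the route is rejoined at 15.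

**Further compounds**
F1 | step 5 | 1-[(1S,3R)-3-chloro-4-methylidenecyclohexyl]ethan-1-one | CC(=O)[C@H]1CCC(=C)[C@H](Cl)C1
F2 | step 8 | (4S)-4-[(1S,3R,4R)-4-bromo-3-chloro-4-methylcyclohexyl]pentane-1,4-diol | C[C@](O)(CCCO)[C@H]1CC[C@@](C)(Br)[C@H](Cl)C1
F3 | step 8 | (5S)-5-[(1S,3R,4R)-4-bromo-3-chloro-4-methylcyclohexyl]-5-methyloxolan-2-ol | OC1CC[C@](C)(O1)[C@H]1CC[C@@](C)(Br)[C@H](Cl)C1
F4 | step 9 | bromo{(3R,6S)-6-[(1S,3R,4R)-4-bromo-3-chloro-4-methylcyclohexyl]-2,2,6-trimethyloxan-3-yl}mercury | CC1(C)O[C@](C)([C@H]2CC[C@@](C)(Br)[C@H](Cl)C2)CC[C@H]1[Hg]Br
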